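**Plan**

- Retrosynthesis: the target (15-O-acetyl-PGA1) is cut at C13=C14 (cross-metathesis with the acetate of the ω-chain alcohol), then at C10=C11 (ring-closing metathesis, which opens the cyclopentenone), then at C9–C10 (vinyl Grignard addition) and last at C8–C12 (α-allylation of a C1–C9 aldehyde ester).
- Forward: C8–C12 is made first and C9–C10 next; the methyl ester is hydrolysed while the molecule still tolerates base; C9 is oxidised; the five-membered ring C8–C9–C10=C11–C12 closes; the C13–C20 chain is joined last.
- Enabling feature: C12 carries two alkenyl arms, C11=C10 inside the ring and C13=C14 in the chain, so it can enter as a divinyl methine without configuration, whose two vinyl groups become different only when one of them closes the ring.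
- Stereochemistry: C8 (R) from the amine catalyst of the allylation; C12 (S) from the choice between the two diastereotopic vinyl groups, steered by C8, in the ring closure; C15 (S) from purchased (S)-oct-1-en-3-ol; 13E from the cross-metathesis.

Key step: step 5

Remark: prostaglandin numbering (C1 carboxyl to C20) is used for positions. The target SMILES is read as (8R,12S,13E,15S)-15-acetoxy-9-oxoprosta-10,13-dien-1-oic acid, and compounds 1, 2, 4 and 9 are taken to be purchasable.

**Route**

Step 1
Reactants: 1 methyl 9-oxononanoate; 2 penta-1,4-dien-3-ol
Product: 3 methyl (8R)-8-formyl-9-vinylundec-10-enoate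
Conditions: [Ir(cod)Cl]2 (3 mol %), (S)-5-(dinaphtho[2,1-d:1',2'-f][1,3,2]dioxaphosphepin-4-yl)-5H-dibenzo[b,f]azepine (12 mol %), (S)-2-{bis[3,5-bis(trifluoromethyl)phenyl](trimethylsilyloxy)methyl}pyrrolidine (15 mol %), (MeO)2P(O)OH (promoter), 2 (2 equiv), ClCH2CH2Cl, 25 °C; short silica pad, used at once
Reagents that add atoms: none
Why: Synergistic enamine and iridium catalysis (branched-selective allylic substitution of a racemic vinyl carbinol by an aldehyde enamine): the phosphoramidite–olefin complex of monovalent iridium ionises 2 to a vinyl-substituted allyliridium species, an analogue of the aryl-substituted ones on which this reaction is established, which is attacked at its substituted carbon by the E-enamine of 1 on the face left open by the diaryl(silyloxy)methyl group of the (S)-amine, so that C8 should arise R, while C12 carries two identical vinyl groups and is not yet a stereocentre, so either antipode of the phosphorus ligand should serve.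

Step 2
Reactants: 3 methyl (8R)-8-formyl-9-vinylundec-10-enoate; 4 vinylmagnesium bromide
Product: 5 methyl (8R)-9-hydroxy-8-(penta-1,4-dien-3-yl)undec-10-enoate (both C9 epimers)
Conditions: 4 (1.2 equiv), THF, −78 °C; then sat. aq. NH4Cl
Reagents that add atoms: vinylmagnesium bromide (4), C=C[Mg]Br
Why: Grignard 1,2-addition to the aldehyde, which at −78 °C is far faster than attack on the methyl ester or enolisation at C8; the new C9 carbinol centre forms without useful control (Felkin–Anh bias only) and both epimers are carried on because C9 becomes a ketone in step 4.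

Step 3
Reactants: 5 methyl (8R)-9-hydroxy-8-(penta-1,4-dien-3-yl)undec-10-enoate
Product: 6 (8R)-9-hydroxy-8-(penta-1,4-dien-3-yl)undec-10-enoic acid (both C9 epimers)
Conditions: LiOH·H2O, THF/MeOH/H2O, 0 °C → rt; then 1 M HCl to pH 3
Reagents that add atoms: lithium hydroxide, [Li+].[OH-]
Why: Ester saponification, placed at the last intermediate that tolerates hydroxide: in 5 the C8 centre is flanked by a carbinol and not by a carbonyl group, so neither epimerisation nor migration of the skipped diene is to be feared, whereas every later intermediate is a base-sensitive enone.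

Step 4
Reactants: 6 (8R)-9-hydroxy-8-(penta-1,4-dien-3-yl)undec-10-enoic acid
Product: 7 (8R)-9-oxo-8-(penta-1,4-dien-3-yl)undec-10-enoic acid
Conditions: Dess–Martin periodinane, CH2Cl2, 0 °C → rt; dilution with pentane/Et2O, filtration, concentration below 25 °C, used at once
Reagents that add atoms: none
Why: Dess–Martin oxidation of the secondary allylic alcohol under non-basic conditions, which converges both C9 epimers to one vinyl ketone, leaves the carboxylic acid and the three alkenes alone and, with a non-aqueous work-up and immediate use, spares the enolisable C8 centre and the polymerisation-prone acryloyl group.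

Step 5
Reactants: 7 (8R)-9-oxo-8-(penta-1,4-dien-3-yl)undec-10-enoic acid
Product: 8 7-[(1R,5S)-2-oxo-5-vinylcyclopent-3-en-1-yl]heptanoic acid
Conditions: RuCl2(H2IMes)(=CH-C6H4-2-O-iPr) (second-generation Hoveyda–Grubbs catalyst; H2IMes = 1,3-dimesitylimidazolidin-2-ylidene; 5 mol %), 1,4-benzoquinone (10 mol %), CH2Cl2 (0.005 M), 40 °C; chromatographic removal of any cis ring isomer
Reagents that add atoms: none
Why: Proposed new method: the ruthenium benzylidene should initiate on one of the two electron-rich vinyl groups at C12 rather than on the electron-poor acryloyl alkene, and the resulting C11 alkylidene adds [2+2] to the C10 acryloyl alkene and cycloreverts, forming C10=C11 and expelling ethylene. The closest known reactions are ring-closing metathesis of hepta-1,6-dien-3-ones to cyclopent-2-enones and substrate-controlled ring-closing metathesis that selects between the diastereotopic vinyl groups of a 1,4-diene next to a stereocentre; their combination on a vinyl ketone is the new element. The single ring, C8–C9–C10=C11–C12, closes by intramolecular alkene metathesis at C10=C11 and is made irreversible by loss of ethylene, while closure between the two C12 vinyl groups would need a cyclopropene and is excluded. The new C12 stereocentre is controlled by the C8 centre alone, with an achiral catalyst: in the transition state leading to the ruthenacyclobutane the unused vinyl group and the C7 chain avoid an eclipsed cis arrangement on the forming ring, so the trans (8R,12S) ring should be favoured. The step needs group selectivity between the two vinyl arms and ring closure in preference to chain growth; the C8 configuration, high dilution and benzoquinone (against ruthenium-hydride migration of the skipped diene) are meant to secure these. Any cis isomer must be separated before enolising conditions are met, because epimerisation at C8 would turn it into the enantiomeric trans ring.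

Step 6
Reactants: 9 (S)-oct-1-en-3-ol
Product: 10 (3S)-oct-1-en-3-yl acetate
Conditions: Ac2O, pyridine, 4-(dimethylamino)pyridine (cat.), CH2Cl2, 0 °C → rt
Reagents that add atoms: acetic anhydride, CC(=O)OC(C)=O
Why: Acylation of a secondary alcohol by nucleophilic catalysis (acetylpyridinium transfer), which does not touch the C–O bond at the stereocentre, so the S configuration of 9 is retained.

Step 7
Reactants: 8 7-[(1R,5S)-2-oxo-5-vinylcyclopent-3-en-1-yl]heptanoic acid; 10 (3S)-oct-1-en-3-yl acetate
Product: 11 (8R,12S,13E,15S)-15-acetoxy-9-oxoprosta-10,13-dien-1-oic acid, that is 7-[(1R,5S)-5-[(1E,3S)-3-acetoxyoct-1-en-1-yl]-2-oxocyclopent-3-en-1-yl]heptanoic acid (target)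
Conditions: RuCl2(H2IMes)(=CH-C6H4-2-O-iPr) (second-generation Hoveyda–Grubbs catalyst, 5–10 mol %), 10 (4 equiv), 1,4-benzoquinone (10 mol %), CH2Cl2, 40 °C
Reagents that add atoms: none
Why: Olefin cross-metathesis of two monosubstituted, allylically branched alkenes, for which homodimerisation of either partner is slow and the E-alkene is strongly favoured sterically; the endocyclic, electron-poor C10=C11 enone alkene should stay out of the reaction, C15 is delivered unchanged by 10, and the neutral medium with benzoquinone as hydride scavenger protects the C8 and C12 centres and the position of the C13 double bond.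

**Compound list**

1 | methyl 9-oxononanoate | COC(=O)CCCCCCCC=O | starting material
2 | penta-1,4-dien-3-ol | C=CC(O)C=C | starting material
3 | methyl (8R)-8-formyl-9-vinylundec-10-enoate | O=C[C@@H](C(C=C)C=C)CCCCCCC(=O)OC | intermediate
4 | vinylmagnesium bromide | C=C[Mg]Br | starting material
5 | methyl (8R)-9-hydroxy-8-(penta-1,4-dien-3-yl)undec-10-enoate (C9 epimers) | C=CC(O)[C@@H](C(C=C)C=C)CCCCCCC(=O)OC | intermediate
6 | (8R)-9-hydroxy-8-(penta-1,4-dien-3-yl)undec-10-enoic acid (C9 epimers) | C=CC(O)[C@@H](C(C=C)C=C)CCCCCCC(=O)O | intermediate
7 | (8R)-9-oxo-8-(penta-1,4-dien-3-yl)undec-10-enoic acid | C=CC(=O)[C@@H](C(C=C)C=C)CCCCCCC(=O)O | intermediate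
8 | 7-[(1R,5S)-2-oxo-5-vinylcyclopent-3-en-1-yl]heptanoic acid | C=C[C@H]1C=CC(=O)[C@@H]1CCCCCCC(=O)O | intermediate
9 | (S)-oct-1-en-3-ol | CCCCC[C@@H](C=C)O | starting material
10 | (3S)-oct-1-en-3-yl acetate | CCCCC[C@@H](C=C)OC(C)=O | intermediate
11 | (8R,12S,13E,15S)-15-acetoxy-9-oxoprosta-10,13-dien-1-oic acid | CCCCC[C@@H](/C=C/[C@H]1C=CC(=O)[C@@H]1CCCCCCC(=O)O)OC(C)=O | target

**Count**

Total steps: 7. Longest linear sequence: 6 (steps 1, 2, 3, 4, 5 and 7; step 6 prepares the coupling partner).

**Steps most likely to fail**

1. Step 5 (labelled). The ring closure may discriminate poorly between the two vinyl groups on C12, so that the cis ring forms alongside the trans one, or chain growth through these vinyl groups may outpace closure onto the electron-poor acryloyl alkene. The fallback uses known chemistry, sets out from vinylmagnesium bromide 4 and returns at 8; C12 is then set by a temporary oxygen at C11 instead of by group selection. Reagent 4 is converted with CuBr·SMe2 (THF, −78 °C) into the magnesium divinylcuprate and added to the commercial PGE1 building block methyl 7-[(3R)-5-oxo-3-(triethylsilyloxy)cyclopent-1-en-1-yl]heptanoate F1. Conjugate addition anti to the silyloxy group and protonation of the enolate to the trans-2,3 arrangement should give methyl 7-[(1R,2R,3R)-5-oxo-3-(triethylsilyloxy)-2-vinylcyclopentyl]heptanoate F2. Warm aqueous acetic acid (AcOH/THF/H2O, 60 °C) removes the silyl group and dehydrates the β-hydroxy ketone, the classical E-to-A conversion of prostaglandins, to methyl 7-[(1R,5S)-2-oxo-5-vinylcyclopent-3-en-1-yl]heptanoate F3. Pig liver esterase in pH 7 phosphate buffer then cleaves the methyl ester to 8.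

2. Step 1. The divinyl carbinol may ionise sluggishly or be attacked at a terminal carbon, giving a conjugated diene in place of the skipped one, and the α-branched aldehyde may lose configurational purity before it is trapped. The fallback sets out from 1 and returns at 3, forming C8–C12 by a sigmatropic shift. Chlorite oxidation (NaClO2, NaH2PO4, 2-methylbut-2-ene, t-BuOH/H2O) gives 9-methoxy-9-oxononanoic acid F4. Carbodiimide esterification with commercial (2E)-penta-2,4-dien-1-ol (DCC, DMAP, CH2Cl2) gives 1-methyl 9-[(2E)-penta-2,4-dien-1-yl] nonanedioate F5. An enantioselective Ireland–Claisen rearrangement follows, through the boron ketene acetal made with a C2-symmetric 2-bromo-4,5-diphenyl-1,3-bis(arylsulfonyl)-1,3,2-diazaborolidine and a tertiary amine (CH2Cl2, −78 °C → rt). More than two equivalents are used because the methyl ester is enolised reversibly as well, and the antipode of the reagent and the amine are chosen to give R. The [3,3] shift bonds C8 to the inner carbon of the dienyl unit and should give (2R)-9-methoxy-9-oxo-2-(penta-1,4-dien-3-yl)nonanoic acid F6. Activation with isobutyl chloroformate and N-methylmorpholine (THF, −15 °C) forms isobutyl carbonic (2R)-9-methoxy-9-oxo-2-(penta-1,4-dien-3-yl)nonanoic anhydride F7, which is reduced in the same flask with NaBH4 to methyl (8R)-8-(hydroxymethyl)-9-vinylundec-10-enoate F8. Dess–Martin periodinane oxidises F8 to 3.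

3. Step 7. Cross-coupling of the two allylically branched alkenes may stall, and slow turnover gives ruthenium hydrides time to move the C13 double bond into conjugation with the ring. The fallback sets out from 8 and 9 and returns at 11; it changes the partner class and introduces the ester after, not before, the C13=C14 bond. Acid 8 and the free alcohol 9 are joined with RuCl2(H2IMes)(=CH-C6H4-2-O-iPr) (second-generation Hoveyda–Grubbs catalyst) in CH2Cl2 at 40 °C, where the allylic hydroxyl accelerates metathesis by hydrogen bonding to a chloride ligand, to give (8R,12S,13E,15S)-15-hydroxy-9-oxoprosta-10,13-dien-1-oic acid F9 (PGA1). Acetic anhydride in pyridine at 0 °C acetylates O15 and transiently the carboxyl group, giving acetic (8R,12S,13E,15S)-15-acetoxy-9-oxoprosta-10,13-dien-1-oic anhydride F10, which stirring with water/THF hydrolyses to 11.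

**Further compounds**

F1 | step 5 | methyl 7-[(3R)-5-oxo-3-(triethylsilyloxy)cyclopent-1-en-1-yl]heptanoate | COC(=O)CCCCCCC1=C[C@H](O[Si](CC)(CC)CC)CC1=O
F2 | step 5 | methyl 7-[(1R,2R,3R)-5-oxo-3-(triethylsilyloxy)-2-vinylcyclopentyl]heptanoate | C=C[C@H]1[C@H](O[Si](CC)(CC)CC)CC(=O)[C@@H]1CCCCCCC(=O)OC
F3 | step 5 | methyl 7-[(1R,5S)-2-oxo-5-vinylcyclopent-3-en-1-yl]heptanoate | C=C[C@H]1C=CC(=O)[C@@H]1CCCCCCC(=O)OC
F4 | step 1 | 9-methoxy-9-oxononanoic acid | COC(=O)CCCCCCCC(=O)O
F5 | step 1 | 1-methyl 9-[(2E)-penta-2,4-dien-1-yl] nonanedioate | COC(=O)CCCCCCCC(=O)OC/C=C/C=C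
F6 | step 1 | (2R)-9-methoxy-9-oxo-2-(penta-1,4-dien-3-yl)nonanoic acid | OC(=O)[C@@H](C(C=C)C=C)CCCCCCC(=O)OC
F7 | step 1 | isobutyl carbonic (2R)-9-methoxy-9-oxo-2-(penta-1,4-dien-3-yl)nonanoic anhydride | CC(C)COC(=O)OC(=O)[C@@H](C(C=C)C=C)CCCCCCC(=O)OC
F8 | step 1 | methyl (8R)-8-(hydroxymethyl)-9-vinylundec-10-enoate | OC[C@@H](C(C=C)C=C)CCCCCCC(=O)OC
F9 | step 7 | (8R,12S,13E,15S)-15-hydroxy-9-oxoprosta-10,13-dien-1-oic acid (PGA1) | CCCCC[C@H](O)/C=C/[C@H]1C=CC(=O)[C@@H]1CCCCCCC(=O)O
F10 | step 7 | acetic (8R,12S,13E,15S)-15-acetoxy-9-oxoprosta-10,13-dien-1-oic anhydride | CCCCC[C@@H](/C=C/[C@H]1C=CC(=O)[C@@H]1CCCCCCC(=O)OC(C)=O)OC(C)=O
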